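## Retrosynthetic overview

1. Feature: the benzene ring (C3a, C4, C5, C6, C7, C7a) has its two bromines meta to each other at C4 and C6 and shares the C3a–C7a edge with the pyrrole ring. This pattern can come from a 5-bromo-1,2-diazine (C7a, C7, C6, C5) joined to a bromoalkyne (C3a, C4).
2. The C3–Br bond is cut first, as a late electrophilic bromination of 4,6-dibromoindole. The pyrrole ring is then taken back to the N-methoxycarbonyl indoline.
3. Key disconnection: C3a–C7a and C4–C5, a retro-[4+2] with N2 put back. It leads to a pyridazin-3-yl carbamate whose nitrogen carries a 4-bromobut-3-ynyl chain.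
4. The precursor is built from 3,5-dibromopyridazine by C3-selective palladium amidation with methyl carbamate, Mitsunobu N-alkylation with but-3-yn-1-ol, and bromination of the alkyne C–H.
5. Ring order: the purchased pyridazine is sacrificed, the five-membered nitrogen ring and the benzene ring form together in one operation, and the pyrrole follows by dehydrogenation.

Key step: step 4

Assumption: with a chelating diphosphine, zerovalent palladium is taken to insert into the C3–Br bond of 3,5-dibromopyridazine (next to N2) ahead of C5–Br, as is usual for 3,5-dihalopyridazines in cross-coupling. The target has no stereocentre.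

## Route

Step 1
Reactants: 1 3,5-dibromopyridazine; 2 methyl carbamate
Product: 3 methyl (5-bromopyridazin-3-yl)carbamate
Conditions: Pd2(dba)3 (cat.), Xantphos (cat.), Cs2CO3, 1,4-dioxane, 80 °C, Ar
Reagents that add atoms: none
Why: Buchwald–Hartwig amidation of a heteroaryl bromide with a primary carbamate: zerovalent palladium on a chelating diphosphine should insert into the C–Br bond next to the ring nitrogen (C3) ahead of C5–Br, Cs2CO3 is too weak a base to drive uncatalysed SNAr of the carbamate at C5, and deprotonation of 3 as it forms makes its ring electron-rich enough to hold back a second coupling.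

Step 2
Reactants: 3 methyl (5-bromopyridazin-3-yl)carbamate; 4 but-3-yn-1-ol
Product: 5 methyl N-(5-bromopyridazin-3-yl)-N-(but-3-yn-1-yl)carbamate
Conditions: PPh3, DIAD, THF, 0 °C to rt
Reagents that add atoms: none
Why: Mitsunobu reaction: the N–H between the ester carbonyl and the electron-poor bromodiazine should be acidic enough to protonate the betaine, and its anion should displace the primary alkoxyphosphonium ion at the exocyclic nitrogen under near-neutral conditions, where neither E2 loss from the homopropargyl unit nor SNAr at C5 should compete.

Step 3
Reactants: 5 methyl N-(5-bromopyridazin-3-yl)-N-(but-3-yn-1-yl)carbamate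
Product: 6 methyl N-(4-bromobut-3-yn-1-yl)-N-(5-bromopyridazin-3-yl)carbamate
Conditions: NBS, AgNO3 (cat.), acetone, rt, dark
Reagents that add atoms: N-bromosuccinimide, O=C1CCC(=O)N1Br
Why: Silver-catalysed electrophilic bromination of a terminal alkyne with NBS, a mild and general C(sp)–H to C(sp)–Br exchange to which the electron-poor bromodiazine and the fully substituted carbamate offer no competing nucleophilic site.

Step 4
Reactants: 6 methyl N-(4-bromobut-3-yn-1-yl)-N-(5-bromopyridazin-3-yl)carbamate
Product: 8 methyl 4,6-dibromoindoline-1-carboxylate, via epidiazeno-bridged adduct 7 (not isolated)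
Conditions: 1,3,5-triisopropylbenzene (0.01 M, degassed), BHT (cat.), Ar, 200–230 °C
Reagents that add atoms: none
Why: Intramolecular inverse-electron-demand Diels–Alder reaction: the electron-poor 1,2-diazine of 6 acts as the 4π component through C3 and C6, the tethered C≡C acts as the 2π component, and the diaza-bridged adduct 7 loses N2 by retro-[4+2], so the arene arrives at the right oxidation level without an oxidant. The closest known reaction type is the thermal conversion of N-acyl-3-(alk-3-ynylamino)pyridazines into N-acylindolines in high-boiling arene solvents, and only the bromine on the alkyne terminus and the bromine on the diazine go beyond that record. The five-membered nitrogen ring closes through the new C3a–C7a bond (the nitrogen, two CH2 groups and the internal alkyne carbon reaching diazine C3), while the benzene ring closes through the new C4–C5 bond and becomes aromatic on cycloreversion. No stereocentre remains in 8, because the two bridgehead centres of 7 are erased with the loss of N2. The step needs regiocontrol, and the three-atom tether enforces it, since the internal alkyne carbon can reach only C3, which places the alkyne bromine at C4 and the diazine C5 bromine at C6. Both C–Br bonds must also outlast the heating: the carbamate (which draws the amino lone pair away from the diazine) and the C5 bromine lower the diene LUMO and hence the temperature needed, while high dilution in a degassed non-polar solvent with a radical inhibitor should suppress bimolecular quaternisation at C5 and radical loss of bromine.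

Step 5
Reactants: 8 methyl 4,6-dibromoindoline-1-carboxylate
Product: 9 4,6-dibromoindoline
Conditions: KOH, MeOH–H2O, reflux
Reagents that add atoms: none
Why: Alkaline carbamate hydrolysis (saponification at the acyl carbon, then loss of the carboxyl carbon as carbonate), helped by the anilide-type leaving ability of the indoline nitrogen, while the two aryl bromides sit on an unactivated benzene ring and cannot undergo SNAr.

Step 6
Reactants: 9 4,6-dibromoindoline
Product: 10 4,6-dibromo-1H-indole
Conditions: activated MnO2 (excess), toluene, 80 °C
Reagents that add atoms: none
Why: Oxidative dehydrogenation of an indoline with activated MnO2, driven by the gain of pyrrole aromaticity and leaving aryl bromides untouched.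

Step 7
Reactants: 10 4,6-dibromo-1H-indole
Product: 11 3,4,6-tribromo-1H-indole
Conditions: NBS (1 equiv), DMF, 0 °C, dark
Reagents that add atoms: N-bromosuccinimide, O=C1CCC(=O)N1Br
Why: Electrophilic aromatic substitution at C3, the enamine-like and most nucleophilic carbon of an N–H indole, with the benzene ring deactivated by its two bromines, so that one equivalent of NBS in the cold should stop at the monobromide in spite of the neighbouring C4 bromine.

## Compound list

1 | 3,5-dibromopyridazine | Brc1cnnc(Br)c1 | starting material
2 | methyl carbamate | COC(N)=O | starting material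
3 | methyl (5-bromopyridazin-3-yl)carbamate | COC(=O)Nc1cc(Br)cnn1 | intermediate
4 | but-3-yn-1-ol | C#CCCO | starting material
5 | methyl N-(5-bromopyridazin-3-yl)-N-(but-3-yn-1-yl)carbamate | COC(=O)N(CCC#C)c1cc(Br)cnn1 | intermediate
6 | methyl N-(4-bromobut-3-yn-1-yl)-N-(5-bromopyridazin-3-yl)carbamate | COC(=O)N(CCC#CBr)c1cc(Br)cnn1 | intermediate
7 | methyl 4,6-dibromo-2,3,5,7a-tetrahydro-5,7a-epidiazenoindole-1-carboxylate (N=N bridge from C5 to C7a, C3a=C4 and C6=C7 double bonds; racemic, bridgeheads fixed by the bicycle) | COC(=O)N1CCC2=C(Br)C3C(Br)=CC12N=N3 | intermediate
8 | methyl 4,6-dibromoindoline-1-carboxylate | COC(=O)N1CCc2c(Br)cc(Br)cc21 | intermediate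
9 | 4,6-dibromoindoline | Brc1cc(Br)c2c(c1)NCC2 | intermediate
10 | 4,6-dibromo-1H-indole | Brc1cc(Br)c2cc[nH]c2c1 | intermediate
11 | 3,4,6-tribromo-1H-indole | Brc1cc(Br)c2c(Br)c[nH]c2c1 | target

## Step count and risks

Total step count: 7. Longest linear sequence: 7 (from 1 to 11).

**Step 4.** The C(sp)–Br bond may break down on heating, by homolysis, loss of HBr or oligomerisation, faster than the cycloaddition proceeds.
- The fallback carries tin instead of bromine through the cycloaddition.
- From 5, Bu3SnOMe with catalytic ZnBr2 in THF should give methyl N-(5-bromopyridazin-3-yl)-N-[4-(tributylstannyl)but-3-yn-1-yl]carbamate F1, whose alkyne is more electron-rich and so better matched to the diazine.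
- Heating as in step 4 should lead, through methyl 6-bromo-4-(tributylstannyl)-2,3,5,7a-tetrahydro-5,7a-epidiazenoindole-1-carboxylate F2, to methyl 6-bromo-4-(tributylstannyl)indoline-1-carboxylate F3.
- Br2 in CH2Cl2 at −78 °C should then replace tin at C4 by ipso-bromodestannylation, and the route is rejoined at 8.
- Tin is preferred to silicon because C4 lies meta to the carbamate nitrogen. Ipso attack on an aryl silane could lose out to bromination at the nitrogen-activated C5 and C7, whereas cleavage of an aryl–tin bond is much faster than either.

**Step 1.** Palladium may insert into the wrong C–Br bond, or into both, which would erode site selectivity.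
- The fallback uses the opposite preference of SNAr for C5 to remove the choice.
- From 1, sodium benzyloxide (BnOH, NaH, THF, 0 °C) should displace the C5 bromide to give 5-(benzyloxy)-3-bromopyridazine F4.
- The only remaining C–Br bond is then amidated with 2 under the conditions of step 1 to give methyl [5-(benzyloxy)pyridazin-3-yl]carbamate F5.
- Hydrogenolysis (H2, Pd/C, MeOH) should free methyl (5-hydroxypyridazin-3-yl)carbamate F6.
- POBr3 in MeCN at 80 °C should convert the hydroxydiazine into the bromide, rejoining the route at 3.

**Step 2.** Proton transfer to the betaine may be too slow, or alkylation may drift to ring nitrogen N2 or to the carbamate oxygen.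
- The fallback forms the N–alkyl bond before the N–aryl bond.
- Commercial 4-(trimethylsilyl)but-3-yn-1-amine and methyl chloroformate (Et3N, CH2Cl2, 0 °C) should give methyl N-[4-(trimethylsilyl)but-3-yn-1-yl]carbamate F7.
- From 1, amidation with this carbamate (Pd2(dba)3, Xantphos, Cs2CO3, dioxane, 100 °C) should give methyl N-(5-bromopyridazin-3-yl)-N-[4-(trimethylsilyl)but-3-yn-1-yl]carbamate F8. The silyl cap keeps the alkyne out of Sonogashira-type coupling.
- NBS with AgNO3 in acetone should then exchange silicon for bromine, and the route is rejoined at 6.

## Further compounds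

F1 | step 4 | methyl N-(5-bromopyridazin-3-yl)-N-[4-(tributylstannyl)but-3-yn-1-yl]carbamate | CCCC[Sn](CCCC)(CCCC)C#CCCN(C(=O)OC)c1cc(Br)cnn1
F2 | step 4 | methyl 6-bromo-4-(tributylstannyl)-2,3,5,7a-tetrahydro-5,7a-epidiazenoindole-1-carboxylate | CCCC[Sn](CCCC)(CCCC)C1=C2CCN(C(=O)OC)C23C=C(Br)C1N=N3
F3 | step 4 | methyl 6-bromo-4-(tributylstannyl)indoline-1-carboxylate | CCCC[Sn](CCCC)(CCCC)c1cc(Br)cc2c1CCN2C(=O)OC
F4 | step 1 | 5-(benzyloxy)-3-bromopyridazine | Brc1cc(OCc2ccccc2)cnn1
F5 | step 1 | methyl [5-(benzyloxy)pyridazin-3-yl]carbamate | COC(=O)Nc1cc(OCc2ccccc2)cnn1
F6 | step 1 | methyl (5-hydroxypyridazin-3-yl)carbamate | COC(=O)Nc1cc(O)cnn1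
F7 | step 2 | methyl N-[4-(trimethylsilyl)but-3-yn-1-yl]carbamate | COC(=O)NCCC#C[Si](C)(C)C
F8 | step 2 | methyl N-(5-bromopyridazin-3-yl)-N-[4-(trimethylsilyl)but-3-yn-1-yl]carbamate | COC(=O)N(CCC#C[Si](C)(C)C)c1cc(Br)cnn1
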